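## Retrosynthetic overview

1. Last disconnection: the spiro 1,3-dioxan-4-one (acylal) opens to a cage β-hydroxy acid and 7-hydroxy-2,2-dimethyl-6-prenyl-2H-chromene-5,8-dione (O-acylation, then oxa-Michael addition at the acyloxy carbon).
2. The C8=C9 bridge of the cage is removed as a propiolate (retro-aldol/retro-Michael), leaving a 6-oxabicyclo[3.2.1]octane-4,8-dione. Cage locants follow 4-oxatricyclo[4.3.1.0(3,7)]dec-8-ene: C1 carbinol bridgehead, C2 ketone, C3 O/prenyl carbon, O4, C5 CMe2, C6 CH, C7 oxygenated bridgehead, C10 CH2.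
3. Key disconnection: in the cage ring C1–C2–C3–C7–C6–C10 the C2 ketone is 1,3 to the C7 oxygen (across C3) and 1,5 to it (through C6–C10–C1). Read with C7 as a ketone, the THF ring O4–C5–C6–C7–C3 is a 5,5-dimethyl-2-prenyl-dihydrofuran-3(2H)-one. Its two α-carbons are joined to the CH2 (bond C10–C6) and the C=O (bond C2–C3) of acryloyl chloride in one enamine α,α′-annulation, made asymmetric by a C2-symmetric pyrrolidine.
4. Ring order: dihydrofuranone (oxa-Michael) → cyclohexanedione ring of the bicycle (key step) → bicyclo[2.2.2]octene (Michael/aldol) → chromenequinone (made separately) → spiro dioxanone last.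

Key step: step 5

Assumption: the spiro acylal carbon and the adjacent CH(prenyl) carbon of the target are taken to be the thermodynamically preferred configurations under reversible oxa-Michael/enolization conditions.

Locants in steps 5–9 (bicyclic compounds) follow 6-oxabicyclo[3.2.1]octane: C1 = CH bridgehead, C2 and C3 = CH2, C4 = ketone, C5 = O/prenyl bridgehead, O6, C7 = CMe2, C8 = bridging ketone.

## Route

Step 1
Reactants: 1 mesityl oxide (4-methylpent-3-en-2-one); 2 prenyl bromide (1-bromo-3-methylbut-2-ene)
Product: 3 2,8-dimethylnona-2,7-dien-4-one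
Conditions: LDA, THF, −78 °C; then 2, −78 to 0 °C
Reagents that add atoms: none
Why: Kinetic deprotonation of the enone with LDA gives the cross-conjugated α′-enolate, which is C-alkylated by the allylic bromide (enolate alkylation); no stereocentre is formed.

Step 2
Reactants: 3 2,8-dimethylnona-2,7-dien-4-one
Product: 4 (±)-5-hydroxy-2,8-dimethylnona-2,7-dien-4-one
Conditions: KHMDS, THF, −78 °C; 3-phenyl-2-(phenylsulfonyl)oxaziridine; AcOH quench
Reagents that add atoms: 3-phenyl-2-(phenylsulfonyl)oxaziridine, O=S(=O)(c1ccccc1)N1OC1c1ccccc1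
Why: Enolate α-hydroxylation with an N-sulfonyloxaziridine at the α′-CH2 of the enone; the carbinol centre forms as a racemate, which is of no consequence because this carbon is planarized in step 5.

Step 3
Reactants: 4 (±)-5-hydroxy-2,8-dimethylnona-2,7-dien-4-one
Product: 5 (±)-5,5-dimethyl-2-(3-methylbut-2-en-1-yl)dihydrofuran-3(2H)-one
Conditions: TsOH·H2O (cat.), CH2Cl2, rt
Reagents that add atoms: none
Why: Acid-catalysed intramolecular oxa-Michael addition (5-endo-trig) of the α′-hydroxyl to the activated β,β-dimethyl enone closes the dihydrofuranone, while the isolated trisubstituted alkene is not activated by the weak acid; no new stereocentre.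

Step 4
Reactants: 5 (±)-5,5-dimethyl-2-(3-methylbut-2-en-1-yl)dihydrofuran-3(2H)-one; 6 (2S,5S)-2,5-dimethylpyrrolidine
Product: 7 (2S,5S)-1-[5,5-dimethyl-2-(3-methylbut-2-en-1-yl)-2,5-dihydrofuran-3-yl]-2,5-dimethylpyrrolidine (both epimers at furan C2; used crude)
Conditions: TiCl4 (0.55 equiv), Et3N, toluene, 0 °C to rt; filtration under argon
Reagents that add atoms: none
Why: TiCl4-mediated enamine formation from a hindered ketone; A(1,3) strain with the 2,5-dimethylpyrrolidine places the double bond toward the unsubstituted CH2 and not toward the O- and prenyl-bearing carbon, and no stereocentre is set.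

Step 5
Reactants: 7 enamine (as above); 8 acryloyl chloride
Product: 11 (1S,5S)-7,7-dimethyl-5-(3-methylbut-2-en-1-yl)-6-oxabicyclo[3.2.1]octane-4,8-dione, via ketene iminium chloride 9 (not isolated), via bicyclic iminium chloride 10 (not isolated)
Conditions: 8 (1.1 equiv), toluene, −40 °C to 80 °C; then aq. AcOH, rt
Reagents that add atoms: water, O
Why: Proposed new method: N-acylation of enamine 7 by 8 and 3-aza-Cope rearrangement of the N-acryloyl enammonium ion form the C1–C2 bond (acryloyl CH2 to the furanone CH2 carbon) and leave iminium ketene 9; proton loss from the other α-carbon gives the tetrasubstituted enamine, whose carbon attacks the ketene carbonyl (6-(enolendo)-exo-trig, the one ring closure of the step) to form the C4–C5 bond and iminium salt 10, which is hydrolysed to 11. The closest known reaction type is the α,α′-annulation of cyclic ketone enamines with acryloyl chloride (bicyclo[3.3.1]nonane-2,9-diones, bicyclo[3.2.1]octane-2,8-diones), combined with the alkylation of C2-symmetric trans-2,5-dimethylpyrrolidine enamines; neither has been shown on a 3-oxotetrahydrofuran or as an asymmetric annulation. C1 is set in the first bond formation: the ring methyl next to the enamine CH shields one face, so the acryloyl carbon is delivered to the opposite face, which with the (2S,5S)-amine should give (1S). C5 is set by the tether, because the three-carbon arm can reach C5 only on the face it occupies at C1, so the racemic C2 of 5 converges to one bridgehead configuration. The step needs the less substituted enamine (CH2 to the CH2 carbon, acyl to the O-bearing carbon), which A(1,3) strain in the hindered enamine secures, and C- over O-acylation in the second bond, which the six-membered geometry of the tethered ketene secures.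

Step 6
Reactants: 11 (1S,5S)-dione (as above)
Product: 12 (1S,5S)-7,7-dimethyl-5-(3-methylbut-2-en-1-yl)-4-(triethylsilyloxy)-6-oxabicyclo[3.2.1]oct-3-en-8-one
Conditions: TESOTf, Et3N, CH2Cl2, 0 °C
Reagents that add atoms: triethylsilyl trifluoromethanesulfonate, CC[Si](CC)(CC)OS(=O)(=O)C(F)(F)F
Why: Soft enolization/O-silylation (silyl enol ether formation); C3–H2 is the only enolizable position because the other α-carbons are a quaternary centre and a bridgehead, and the amine base does not cleave the non-enolizable 1,3-diketone.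

Step 7
Reactants: 12 silyl enol ether (as above)
Product: 14 (1S,3R,5R)-7,7-dimethyl-5-(3-methylbut-2-en-1-yl)-3-(triethylsilyloxy)-6-oxabicyclo[3.2.1]octane-4,8-dione, via exo silyloxy epoxide 13 (not isolated)
Conditions: 3-phenyl-2-(phenylsulfonyl)oxaziridine, CHCl3, 50 °C
Reagents that add atoms: 3-phenyl-2-(phenylsulfonyl)oxaziridine, O=S(=O)(c1ccccc1)N1OC1c1ccccc1
Why: Rubottom-type oxidation of the silyl enol ether with an N-sulfonyloxaziridine, which spares the prenyl alkene: oxygen enters from the exo face (syn to the C8 bridge, away from the O6–C7 bridge and its endo methyl), and 1,4-silyl migration opens epoxide 13 to the α-silyloxy ketone without a free alkoxide, which would invite retro-Claisen cleavage; C3 becomes (R) but is re-planarized in step 9.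

Step 8
Reactants: 15 propiolic acid; 16 allyl alcohol
Product: 17 allyl propiolate
Conditions: TsOH (cat.), benzene, reflux, Dean–Stark
Reagents that add atoms: none
Why: Fischer esterification driven by azeotropic removal of water; no stereocentre.

Step 9
Reactants: 14 α-silyloxy dione (as above); 17 allyl propiolate
Product: 19 allyl (1R,3R,6R,7S)-7-hydroxy-5,5-dimethyl-3-(3-methylbut-2-en-1-yl)-2-oxo-1-(triethylsilyloxy)-4-oxatricyclo[4.3.1.0(3,7)]dec-8-ene-8-carboxylate, via lithium allenolate 18 (not isolated)
Conditions: LiHMDS, THF, −78 to 0 °C; recool to −78 °C, 17; AcOH quench at −78 °C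
Reagents that add atoms: none
Why: Tandem Michael addition/intramolecular aldol: the lithium enolate of 14 (its only acidic C–H) adds to the propiolate from the exo face, which puts the new vinyl carbon on the side of the C8 ketone and the silyloxy group endo (cage C1), and allenolate 18 then attacks that ketone in the allene plane on the side cis to the ring carbon (six-membered closure), which gives the cis ring alkene and the C7 alkoxide, held as a lithium chelate with the ester until the cold quench.

Step 10
Reactants: 19 cage silyl ether (as above)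
Product: 20 allyl (1R,3R,6R,7S)-1,7-dihydroxy-5,5-dimethyl-3-(3-methylbut-2-en-1-yl)-2-oxo-4-oxatricyclo[4.3.1.0(3,7)]dec-8-ene-8-carboxylate
Conditions: HF·pyridine, pyridine/THF, 0 °C to rt
Reagents that add atoms: none
Why: Fluoride-mediated cleavage of the tertiary silyl ether under buffered, weakly acidic conditions that avoid alkoxide-driven retro-aldol opening of the cage; no stereocentre changes.

Step 11
Reactants: 20 cage diol allyl ester (as above)
Product: 21 (1R,3R,6R,7S)-1,7-dihydroxy-5,5-dimethyl-3-(3-methylbut-2-en-1-yl)-2-oxo-4-oxatricyclo[4.3.1.0(3,7)]dec-8-ene-8-carboxylic acid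
Conditions: Pd(PPh3)4 (cat.), morpholine, THF, rt
Reagents that add atoms: none
Why: Pd(0)-catalysed allyl ester cleavage (Tsuji–Trost deallylation) with morpholine as allyl acceptor frees the acid without hydroxide, which protects the β-hydroxy ketone and α-ketol units, and the prenyl groups are not allylic esters.

Step 12
Reactants: 22 phloroglucinol (excess); 23 3-methylbut-2-enal
Product: 24 2,2-dimethyl-2H-chromene-5,7-diol
Conditions: pyridine, 110 °C
Reagents that add atoms: none
Why: Condensation of the triphenol with the enal and oxa-6π electrocyclization of the resulting ortho-quinone methide (2H-chromene annulation), with excess phloroglucinol to limit double annulation; no stereocentre.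

Step 13
Reactants: 24 2,2-dimethyl-2H-chromene-5,7-diol
Product: 25 7-hydroxy-2,2-dimethyl-2H-chromene-5,8-dione
Conditions: Fremy's salt (2.2 equiv), KH2PO4 buffer, acetone/H2O, 0 °C to rt
Reagents that add atoms: potassium nitrosodisulfonate (Fremy's salt), [K+].[K+].[O]N(S(=O)(=O)[O-])S(=O)(=O)[O-]
Why: Teuber oxidation of the 5-phenol at its free para position C8 gives the para-quinone and leaves the 7-hydroxyl as the vinylogous acid; no stereocentre.

Step 14
Reactants: 25 7-hydroxy-2,2-dimethyl-2H-chromene-5,8-dione; 2 prenyl bromide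
Product: 26 7-hydroxy-2,2-dimethyl-6-(3-methylbut-2-en-1-yl)-2H-chromene-5,8-dione
Conditions: LiH, DMSO, rt; then 2
Reagents that add atoms: none
Why: C-Alkylation of the lithium salt of the 2-hydroxyquinone (a vinylogous carboxylate) at its only free ring carbon, the alkylation type used for 3-prenyl-2-hydroxy-1,4-quinones of the lapachol class; no stereocentre.

Step 15
Reactants: 21 cage dihydroxy acid (as above); 26 prenylated hydroxyquinone (as above)
Product: 28 CNP0222516.1 (target), via acyloxyquinone ester 27 (not isolated)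
Conditions: DCC, DMAP (cat.), CH2Cl2, 0 °C to rt
Reagents that add atoms: none
Why: Steglich O-acylation of the vinylogous acid hydroxyl of 26 gives acyloxyquinone 27, whose cage C7 hydroxyl adds to the acyloxy-bearing quinone carbon (6-exo-trig oxa-Michael addition) with C-protonation of the enolate; the spiro carbon and the CH(prenyl) carbon should settle under thermodynamic control (both events are reversible under DMAP), with prenyl trans to the bulky cage ether oxygen.

## Compound list

1 | mesityl oxide (4-methylpent-3-en-2-one) | CC(C)=CC(C)=O | starting material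
2 | prenyl bromide (1-bromo-3-methylbut-2-ene) | CC(C)=CCBr | starting material
3 | 2,8-dimethylnona-2,7-dien-4-one | CC(C)=CC(=O)CCC=C(C)C | intermediate
4 | (±)-5-hydroxy-2,8-dimethylnona-2,7-dien-4-one | CC(C)=CC(=O)C(O)CC=C(C)C | intermediate
5 | (±)-5,5-dimethyl-2-(3-methylbut-2-en-1-yl)dihydrofuran-3(2H)-one | CC(C)=CCC1OC(C)(C)CC1=O | intermediate
6 | (2S,5S)-2,5-dimethylpyrrolidine | C[C@H]1CC[C@H](C)N1 | starting material
7 | (2S,5S)-1-[5,5-dimethyl-2-(3-methylbut-2-en-1-yl)-2,5-dihydrofuran-3-yl]-2,5-dimethylpyrrolidine (furan C2 epimers) | CC(C)=CCC1OC(C)(C)C=C1N2[C@@H](C)CC[C@@H]2C | intermediate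
8 | acryloyl chloride | C=CC(Cl)=O | starting material
9 | ketene iminium chloride: pyrrolidinium ylidene of the furanone carrying a CH2–CH=C=O arm on the former CH2 carbon (that carbon configured as C1 of 11) | CC(C)=CCC1OC(C)(C)[C@H](CC=C=O)C1=[N+]2[C@@H](C)CC[C@@H]2C.[Cl-] | intermediate
10 | bicyclic iminium chloride: C8 (2S,5S)-2,5-dimethylpyrrolidinium ylidene of 11 | C1C[C@H]2C(C)(C)O[C@@](CC=C(C)C)(C1=O)C2=[N+]3[C@@H](C)CC[C@@H]3C.[Cl-] | intermediate
11 | (1S,5S)-7,7-dimethyl-5-(3-methylbut-2-en-1-yl)-6-oxabicyclo[3.2.1]octane-4,8-dione | C1C[C@H]2C(C)(C)O[C@@](CC=C(C)C)(C1=O)C2=O | intermediate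
12 | (1S,5S)-7,7-dimethyl-5-(3-methylbut-2-en-1-yl)-4-(triethylsilyloxy)-6-oxabicyclo[3.2.1]oct-3-en-8-one | CC[Si](CC)(CC)OC1=CC[C@H]2C(C)(C)O[C@]1(CC=C(C)C)C2=O | intermediate
13 | exo 3,4-epoxide of 12 (α-silyloxy epoxide, oxygen syn to the C8 bridge) | O1[C@@H]2C[C@H]3C(C)(C)O[C@@](CC=C(C)C)([C@]12O[Si](CC)(CC)CC)C3=O | intermediate
14 | (1S,3R,5R)-7,7-dimethyl-5-(3-methylbut-2-en-1-yl)-3-(triethylsilyloxy)-6-oxabicyclo[3.2.1]octane-4,8-dione (silyloxy exo) | CC[Si](CC)(CC)O[C@@H]1C[C@H]2C(C)(C)O[C@@](CC=C(C)C)(C1=O)C2=O | intermediate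
15 | propiolic acid | C#CC(=O)O | starting material
16 | allyl alcohol | C=CCO | starting material
17 | allyl propiolate | C#CC(=O)OCC=C | intermediate
18 | lithium allenolate: Michael adduct of the C3 enolate of 14 with 17 (new C–C bond exo at C3) | [Li]OC(OCC=C)=C=C[C@]1(O[Si](CC)(CC)CC)C[C@H]2C(C)(C)O[C@@](CC=C(C)C)(C1=O)C2=O | intermediate
19 | allyl (1R,3R,6R,7S)-7-hydroxy-5,5-dimethyl-3-(3-methylbut-2-en-1-yl)-2-oxo-1-(triethylsilyloxy)-4-oxatricyclo[4.3.1.0(3,7)]dec-8-ene-8-carboxylate | C=CCOC(=O)C1=C[C@]2(O[Si](CC)(CC)CC)C[C@H]3C(C)(C)O[C@@](CC=C(C)C)(C2=O)[C@@]13O | intermediate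
20 | allyl (1R,3R,6R,7S)-1,7-dihydroxy-5,5-dimethyl-3-(3-methylbut-2-en-1-yl)-2-oxo-4-oxatricyclo[4.3.1.0(3,7)]dec-8-ene-8-carboxylate | C=CCOC(=O)C1=C[C@]2(O)C[C@H]3C(C)(C)O[C@@](CC=C(C)C)(C2=O)[C@@]13O | intermediate
21 | (1R,3R,6R,7S)-1,7-dihydroxy-5,5-dimethyl-3-(3-methylbut-2-en-1-yl)-2-oxo-4-oxatricyclo[4.3.1.0(3,7)]dec-8-ene-8-carboxylic acid | OC(=O)C1=C[C@]2(O)C[C@H]3C(C)(C)O[C@@](CC=C(C)C)(C2=O)[C@@]13O | intermediate
22 | phloroglucinol (benzene-1,3,5-triol) | Oc1cc(O)cc(O)c1 | starting material
23 | 3-methylbut-2-enal | CC(C)=CC=O | starting material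
24 | 2,2-dimethyl-2H-chromene-5,7-diol | CC1(C)C=Cc2c(O)cc(O)cc2O1 | intermediate
25 | 7-hydroxy-2,2-dimethyl-2H-chromene-5,8-dione | CC1(C)C=CC2=C(O1)C(=O)C(O)=CC2=O | intermediate
26 | 7-hydroxy-2,2-dimethyl-6-(3-methylbut-2-en-1-yl)-2H-chromene-5,8-dione | CC(C)=CCC1=C(O)C(=O)C2=C(C=CC(C)(C)O2)C1=O | intermediate
27 | acyloxyquinone ester: 2,2-dimethyl-6-(3-methylbut-2-en-1-yl)-5,8-dioxo-2H-chromen-7-yl ester of acid 21 | CC(C)=CCC1=C(OC(=O)C2=C[C@]3(O)C[C@H]4C(C)(C)O[C@@](CC=C(C)C)(C3=O)[C@@]24O)C(=O)C2=C(C=CC(C)(C)O2)C1=O | intermediate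
28 | CNP0222516.1: spiro acylal in which O7 and the C8 carboxyl oxygen of the cage are both bonded to C7 of a 2,2-dimethyl-6-prenyl-6,7-dihydro-2H-chromene-5,8-dione (chromene C6 S, spiro C7 S; cage 1R,3R,6S,7S, free 1-OH) | CC(C)=CC[C@H]1C(=O)C2=C(OC(C)(C)C=C2)C(=O)[C@@]12OC(=O)C1=C[C@]3(O)C[C@H]4C(C)(C)O[C@@](CC=C(C)C)(C3=O)[C@@]14O2 | target

## Step count and risks

Total step count: 15. Longest linear sequence: 11 steps (steps 1–7, 9–11 and 15, from mesityl oxide).

Steps most likely to fail:

1. Step 5 (proposed new method). What may go wrong: weak or reversed facial selection in the first C–C bond formation, so that the enantiomeric excess is eroded, or sluggish enamine formation and N-acylation with the hindered amine. If only the sense of induction is reversed, the (2R,5R)-amine is used instead. Fallback with known chemistry, setting out from 5: condensation with pyrrolidine (TsOH cat., toluene, Dean–Stark) should give the achiral-amine enamine 1-[5,5-dimethyl-2-(3-methylbut-2-en-1-yl)-2,5-dihydrofuran-3-yl]pyrrolidine F1. The established α,α′-annulation with acryloyl chloride 8 (toluene, reflux, then buffered hydrolysis) should then give racemic 7,7-dimethyl-5-(3-methylbut-2-en-1-yl)-6-oxabicyclo[3.2.1]octane-4,8-dione F2. Preparative chromatography on a chiral stationary phase separates it into 11 and the (1R,5R)-enantiomer of 11 F3, and the route is rejoined at 11.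

2. Step 9. What may go wrong: the allenolate closes onto the adjacent C4 carbonyl (cyclobutene formation and ring expansion) instead of the C8 ketone, the cage alkoxide opens by retro-aldol cleavage before the quench, or the enolate is protonated by the acetylenic C–H. Removal of the endo C3–H of 14 may also be slow. Fallback, setting out from 14: the Michael addition to 17 is run with a substoichiometric amount of KHMDS, so that unreacted 14 protonates the allenolate as it forms, to give the enoate allyl (E)-3-[(1S,3R,5R)-7,7-dimethyl-5-(3-methylbut-2-en-1-yl)-4,8-dioxo-3-(triethylsilyloxy)-6-oxabicyclo[3.2.1]octan-3-yl]prop-2-enoate F4. Lithium thiophenolate (THF, −78 to 0 °C) then adds to the β-carbon and the ester enolate closes onto the C8 ketone (thia-Michael/aldol), giving the 9-phenylthio cage ester F5. NaIO4 oxidation gives the 9-phenylsulfinyl cage ester F6, and thermal syn-elimination (toluene, 90 °C) restores the C8=C9 alkene and returns to the route at 19.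

3. Step 15. What may go wrong: the tetrahedral intermediate of the oxa-Michael addition expels the carboxylate (acyl transfer to give a quinonyl ether acid) instead of being protonated on carbon, or the spiro and CH(prenyl) centres equilibrate to another diastereomer. Fallback, setting out from 21 and 26: 21 is persilylated (TMSCl, imidazole) to trimethylsilyl (1R,3R,6S,7S)-5,5-dimethyl-3-(3-methylbut-2-en-1-yl)-2-oxo-1,7-bis(trimethylsilyloxy)-4-oxatricyclo[4.3.1.0(3,7)]dec-8-ene-8-carboxylate F7. TMSOTf-catalysed acetalization (CH2Cl2, −78 °C, the established route from silylated β-hydroxy acids and carbonyl compounds to 1,3-dioxan-4-ones) with the C7 carbonyl of the ortho-quinonoid tautomer of 26 closes the dioxanone from both oxygens at once, outside the acyl-transfer manifold. Aqueous work-up removes the remaining C1 silyl ether, and tautomerization to the enedione returns to the route at 28.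

Further compounds
F1 | step 5 | 1-[5,5-dimethyl-2-(3-methylbut-2-en-1-yl)-2,5-dihydrofuran-3-yl]pyrrolidine | CC(C)=CCC1OC(C)(C)C=C1N2CCCC2
F2 | step 5 | racemic 7,7-dimethyl-5-(3-methylbut-2-en-1-yl)-6-oxabicyclo[3.2.1]octane-4,8-dione | CC(C)=CCC12OC(C)(C)C(CCC1=O)C2=O
F3 | step 5 | (1R,5R)-enantiomer of 11 | C1C[C@@H]2C(C)(C)O[C@](CC=C(C)C)(C1=O)C2=O
F4 | step 9 | allyl (E)-3-[(1S,3R,5R)-7,7-dimethyl-5-(3-methylbut-2-en-1-yl)-4,8-dioxo-3-(triethylsilyloxy)-6-oxabicyclo[3.2.1]octan-3-yl]prop-2-enoate | C=CCOC(=O)/C=C/[C@]1(O[Si](CC)(CC)CC)C[C@H]2C(C)(C)O[C@@](CC=C(C)C)(C1=O)C2=O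
F5 | step 9 | 9-phenylthio cage ester (8,9-dihydro-9-(phenylthio) analogue of 19; C8 and C9 epimers) | C=CCOC(=O)C1C(Sc2ccccc2)[C@]2(O[Si](CC)(CC)CC)C[C@H]3C(C)(C)O[C@@](CC=C(C)C)(C2=O)[C@@]13O
F6 | step 9 | 9-phenylsulfinyl cage ester (sulfoxide of F5) | C=CCOC(=O)C1C(S(=O)c2ccccc2)[C@]2(O[Si](CC)(CC)CC)C[C@H]3C(C)(C)O[C@@](CC=C(C)C)(C2=O)[C@@]13O
F7 | step 15 | trimethylsilyl (1R,3R,6S,7S)-5,5-dimethyl-3-(3-methylbut-2-en-1-yl)-2-oxo-1,7-bis(trimethylsilyloxy)-4-oxatricyclo[4.3.1.0(3,7)]dec-8-ene-8-carboxylate | C[Si](C)(C)OC(=O)C1=C[C@]2(O[Si](C)(C)C)C[C@H]3C(C)(C)O[C@@](CC=C(C)C)(C2=O)[C@@]13O[Si](C)(C)C
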